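**Plan**

Numbering follows benzofuran (O1, C2, C3, C3a, C4–C7, C7a). Ring A is the benzene ring and ring B is the dihydrofuran ring.
Cuts: first C5–CH2 of the allyl group, back to the C6 O-allyl ether. Then O1–C7a and C2–C3 together, which opens ring B into 3,4,5-trimethoxybenzaldehyde and a 4-ethylphenol ether whose C7a carries a p-tolylsulfinyl group that is absent from the target. Last C7a–S and C3–CH3, back to 3-bromo-4-methylphenol.
Enabling feature: in ring A, the carbon that must receive O1 (C7a) is ortho to C3a, which bears the benzylic stereocentre C3, and meta to the C6 oxygen. A sulfinyl group on C7a therefore lies 1,4 to C3, where it acidifies and controls it through an O–Li chelate. It also sits on the carbon where it can leave as sulfenate, and the C6 oxygen does not oppose the negative charge of the ipso attack.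
Forward order: ring A is bought, sulfur is put on C7a, C3 is completed by methylation, ring B is closed in one flask with loss of the sulfur helper, and the allyl group goes onto O6 and then onto C5.
Stereochemistry: the sulfur stereocentre comes from menthyl p-toluenesulfinate. It sets C3 by 1,4-induction. C2 follows from the lithium-bridged addition and from the trans-selective ring closure.

Key step: step 4

Assumption: the sense of the 1,4-induction ((S)-sulfur giving (S)-C3) is presumed for the O–Li chelate of step 4. If it proves opposite, the equally available (1S,2R,5S)-menthyl (R)-p-toluenesulfinate is used in step 2 and nothing else changes.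

**Step 1**
Reactants: 1 3-bromo-4-methylphenol
Product: 2 (3-bromo-4-methylphenoxy)triisopropylsilane
Conditions: NaH, THF, 0 °C; TIPSCl, 0 °C → rt
Reagents that add atoms: triisopropylsilyl chloride, CC(C)[Si](Cl)(C(C)C)C(C)C
Why: O-silylation of the sodium phenoxide (Williamson-type substitution at silicon) installs a base-stable, bulky and non-coordinating group that should shield C7–H in steps 3 and 4.

**Step 2**
Reactants: 2 (3-bromo-4-methylphenoxy)triisopropylsilane; 3 (1R,2S,5R)-menthyl (S)-p-toluenesulfinate
Product: 5 (S)-triisopropyl{4-methyl-3-[(4-methylphenyl)sulfinyl]phenoxy}silane, via aryl Grignard reagent 4 (not isolated)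
Conditions: Mg, THF, 50 °C; then added to 3, toluene, 0 °C
Reagents that add atoms: none
Why: Andersen sulfoxide synthesis, in which the aryl Grignard reagent displaces mentholate from the sulfinate with inversion at sulfur and so sets the (S)-sulfur stereocentre.

**Step 3**
Reactants: 5 (S)-triisopropyl{4-methyl-3-[(4-methylphenyl)sulfinyl]phenoxy}silane
Product: 7 (S)-{4-ethyl-3-[(4-methylphenyl)sulfinyl]phenoxy}triisopropylsilane, via benzyllithium 6 (not isolated)
Conditions: LDA (1.0 equiv), THF, −78 °C; MeI, −78 °C
Reagents that add atoms: iodomethane, CI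
Why: Sulfinyl-directed lateral lithiation followed by SN2 methylation of the ortho-sulfinyl benzyl carbanion, with no excess base so that the less acidic product is not methylated again.

**Step 4**
Reactants: 7 (S)-{4-ethyl-3-[(4-methylphenyl)sulfinyl]phenoxy}triisopropylsilane; 8 3,4,5-trimethoxybenzaldehyde
Product: 11 triisopropyl{[(2S,3S)-3-methyl-2-(3,4,5-trimethoxyphenyl)-2,3-dihydrobenzofuran-6-yl]oxy}silane, via chelated benzyllithium 9 (not isolated), via lithium alkoxide 10 (not isolated)
Conditions: LDA (1.1 equiv), THF, −78 °C; 8, −78 °C; then KOtBu (1.2 equiv), −78 → 50 °C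
Reagents that add atoms: none
Why: Proposed new method: LDA removes a benzylic proton next to the sulfinyl group, and the lithium of 9 sits in a six-membered chelate (C3, C3a, C7a, S, O, Li), so aldehyde 8, bound to the same lithium, is attacked on the lithium-bearing face (C2–C3 bond, alkoxide 10); after exchange to the potassium alkoxide, O1 adds to C7a, directly or after prior addition to sulfur, and p-toluenesulfenate leaves (O1–C7a bond), so the helper is removed in the same flask. The closest known reaction types are the addition of ortho-sulfinyl benzyl carbanions to aldehydes, the tandem addition of such carbanions to imines with intramolecular ipso-substitution of the sulfinyl group to give indolines, and the KOtBu-promoted etherification of aryl sulfoxides by alkoxides; the oxygen version of the tandem has not been shown. Ring B closes by 5-exo-trig attack of O1 on C7a (addition–elimination through a Meisenheimer-type intermediate). C3 (S) is controlled by the (S)-sulfur centre through the chelate; C2 (S) is controlled by the lithium-bridged transition state, in which the trimethoxyphenyl group lies anti to C3a, and again by the ring closure, which should be faster for the anti alkoxide because aryl and methyl end up trans on ring B. The step needs lateral deprotonation instead of attack at C7–H or at the tolyl methyl group, which the chelating sulfinyl oxygen and the shielding OTIPS group should secure, and it needs substitution at an unactivated arene carbon, which is helped by the five-membered closure, the sulfenate leaving group, the potassium counterion and the meta position of the C6 oxygen relative to C7a.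

**Step 5**
Reactants: 11 triisopropyl{[(2S,3S)-3-methyl-2-(3,4,5-trimethoxyphenyl)-2,3-dihydrobenzofuran-6-yl]oxy}silane
Product: 13 (2S,3S)-6-(allyloxy)-3-methyl-2-(3,4,5-trimethoxyphenyl)-2,3-dihydrobenzofuran, via cesium phenoxide 12 (not isolated)
Conditions: CsF, allyl bromide, DMF, rt
Reagents that add atoms: allyl bromide, C=CCBr
Why: Fluoride cleavage of the aryl silyl ether and Williamson allylation of the freed phenoxide in one pot, under conditions that touch neither C2 nor C3.

**Step 6**
Reactants: 13 (2S,3S)-6-(allyloxy)-3-methyl-2-(3,4,5-trimethoxyphenyl)-2,3-dihydrobenzofuran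
Product: 15 (2S,3S)-5-allyl-3-methyl-2-(3,4,5-trimethoxyphenyl)-2,3-dihydrobenzofuran-6-ol, via ortho-dienone 14 (not isolated)
Conditions: PhNEt2, 190 °C
Reagents that add atoms: none
Why: Aromatic Claisen rearrangement ([3,3]-sigmatropic shift, then tautomerisation of 14), which should favour C5 (para to O1, unhindered, favoured by the bond fixation of the fused five-membered ring) over C7 (between two oxygens, next to the ring fusion) and leaves C2 and C3 untouched.

**Compound list**

1 | 3-bromo-4-methylphenol | Cc1ccc(O)cc1Br | starting material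
2 | (3-bromo-4-methylphenoxy)triisopropylsilane | Cc1ccc(O[Si](C(C)C)(C(C)C)C(C)C)cc1Br | intermediate
3 | (1R,2S,5R)-menthyl (S)-p-toluenesulfinate | CC(C)[C@@H]1CC[C@@H](C)C[C@H]1O[S@](=O)c1ccc(C)cc1 | starting material
4 | [2-methyl-5-(triisopropylsilyloxy)phenyl]magnesium bromide | Cc1ccc(O[Si](C(C)C)(C(C)C)C(C)C)cc1[Mg]Br | intermediate
5 | (S)-triisopropyl{4-methyl-3-[(4-methylphenyl)sulfinyl]phenoxy}silane | Cc1ccc(cc1)[S@](=O)c1cc(O[Si](C(C)C)(C(C)C)C(C)C)ccc1C | intermediate
6 | benzyllithium derived from 5 | Cc1ccc(cc1)[S@](=O)c1cc(O[Si](C(C)C)(C(C)C)C(C)C)ccc1C[Li] | intermediate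
7 | (S)-{4-ethyl-3-[(4-methylphenyl)sulfinyl]phenoxy}triisopropylsilane | Cc1ccc(cc1)[S@](=O)c1cc(O[Si](C(C)C)(C(C)C)C(C)C)ccc1CC | intermediate
8 | 3,4,5-trimethoxybenzaldehyde | COc1cc(C=O)cc(OC)c1OC | starting material
9 | chelated alpha-methylbenzyllithium derived from 7 | Cc1ccc(cc1)[S@](=O)c1cc(O[Si](C(C)C)(C(C)C)C(C)C)ccc1[C@H](C)[Li] | intermediate
10 | lithium (1S,2S)-2-{2-[(S)-p-tolylsulfinyl]-4-(triisopropylsilyloxy)phenyl}-1-(3,4,5-trimethoxyphenyl)propan-1-olate | Cc1ccc(cc1)[S@](=O)c1cc(O[Si](C(C)C)(C(C)C)C(C)C)ccc1[C@H](C)[C@H]([O-])c1cc(OC)c(OC)c(OC)c1.[Li+] | intermediate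
11 | triisopropyl{[(2S,3S)-3-methyl-2-(3,4,5-trimethoxyphenyl)-2,3-dihydrobenzofuran-6-yl]oxy}silane | CC(C)[Si](Oc1ccc2c(c1)O[C@H](c1cc(OC)c(OC)c(OC)c1)[C@H]2C)(C(C)C)C(C)C | intermediate
12 | cesium (2S,3S)-3-methyl-2-(3,4,5-trimethoxyphenyl)-2,3-dihydrobenzofuran-6-olate | [Cs+].[O-]c1ccc2c(c1)O[C@H](c1cc(OC)c(OC)c(OC)c1)[C@H]2C | intermediate
13 | (2S,3S)-6-(allyloxy)-3-methyl-2-(3,4,5-trimethoxyphenyl)-2,3-dihydrobenzofuran | C=CCOc1ccc2c(c1)O[C@H](c1cc(OC)c(OC)c(OC)c1)[C@H]2C | intermediate
14 | (2S,3S)-5-allyl-3-methyl-2-(3,4,5-trimethoxyphenyl)-3,5-dihydrobenzofuran-6(2H)-one (either configuration at C5) | C=CCC1C=C2C(=CC1=O)O[C@H](c1cc(OC)c(OC)c(OC)c1)[C@H]2C | intermediate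
15 | (2S,3S)-5-allyl-3-methyl-2-(3,4,5-trimethoxyphenyl)-2,3-dihydrobenzofuran-6-ol | C=CCc1cc2c(cc1O)O[C@H](c1cc(OC)c(OC)c(OC)c1)[C@H]2C | target

**Step count and risks**

Total steps: 6. Longest linear sequence: 6 (1 → 15).

Steps most likely to fail:

Step 4. Several things may go wrong:
- The alkoxide may fail to displace the sulfinyl group from the unactivated ring carbon.
- Reversible addition under the potassium conditions may erode the control at C2 and C3, or lose the carbanion through aryl migration of the Truce–Smiles type.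
- Deprotonation may stray to C7 or to the tolyl methyl group.

The fallback uses known chemistry and makes the C–O bond by copper catalysis instead of anionic ipso-substitution. It sets out from 7 and 8. The LDA-mediated addition is quenched at −78 °C with aqueous NH4Cl to give (1S,2S)-2-{2-[(S)-p-tolylsulfinyl]-4-(triisopropylsilyloxy)phenyl}-1-(3,4,5-trimethoxyphenyl)propan-1-ol F1, which is freed from any C2 epimer. Sulfoxide–lithium exchange with t-BuLi (THF, −78 °C) and trapping of the aryllithium with I2 gives (1S,2S)-2-[2-iodo-4-(triisopropylsilyloxy)phenyl]-1-(3,4,5-trimethoxyphenyl)propan-1-ol F2. Intramolecular Ullmann-type O-arylation (CuI, 1,10-phenanthroline, Cs2CO3, toluene, 110 °C) closes ring B and comes back to the route at 11.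

Step 6. Regioselectivity may be poor, with part of the allyl group migrating to C7. The fallback replaces the sigmatropic shift by a cross-coupling. It sets out from 11. TBAF (THF, 0 °C) gives (2S,3S)-3-methyl-2-(3,4,5-trimethoxyphenyl)-2,3-dihydrobenzofuran-6-ol F3. NIS (MeCN, −20 °C) should iodinate the most activated and least hindered position, C5 (ortho to the hydroxyl group, para to O1), to give (2S,3S)-5-iodo-3-methyl-2-(3,4,5-trimethoxyphenyl)-2,3-dihydrobenzofuran-6-ol F4. Stille coupling with allyltributylstannane (Pd(PPh3)4, LiCl, DMF, 80 °C) comes back to the route at 15.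

Step 3. A second methylation or a misdirected lithiation may occur. The fallback completes the ethyl group before sulfur is introduced. It sets out from 2. Wohl–Ziegler bromination (NBS, AIBN, PhCF3, reflux) gives [3-bromo-4-(bromomethyl)phenoxy]triisopropylsilane F5. Copper-catalysed coupling with MeMgBr (Li2CuCl4 cat., THF, −20 °C) gives (3-bromo-4-ethylphenoxy)triisopropylsilane F6. Mg in THF gives [2-ethyl-5-(triisopropylsilyloxy)phenyl]magnesium bromide F7, which reacts with 3 as in step 2 and comes back to the route at 7.

**Further compounds**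

F1 | step 4 | (1S,2S)-2-{2-[(S)-p-tolylsulfinyl]-4-(triisopropylsilyloxy)phenyl}-1-(3,4,5-trimethoxyphenyl)propan-1-ol | Cc1ccc(cc1)[S@](=O)c1cc(O[Si](C(C)C)(C(C)C)C(C)C)ccc1[C@H](C)[C@H](O)c1cc(OC)c(OC)c(OC)c1
F2 | step 4 | (1S,2S)-2-[2-iodo-4-(triisopropylsilyloxy)phenyl]-1-(3,4,5-trimethoxyphenyl)propan-1-ol | CC(C)[Si](Oc1ccc([C@H](C)[C@H](O)c2cc(OC)c(OC)c(OC)c2)c(I)c1)(C(C)C)C(C)C
F3 | step 6 | (2S,3S)-3-methyl-2-(3,4,5-trimethoxyphenyl)-2,3-dihydrobenzofuran-6-ol | Oc1ccc2c(c1)O[C@H](c1cc(OC)c(OC)c(OC)c1)[C@H]2C
F4 | step 6 | (2S,3S)-5-iodo-3-methyl-2-(3,4,5-trimethoxyphenyl)-2,3-dihydrobenzofuran-6-ol | Ic1cc2c(cc1O)O[C@H](c1cc(OC)c(OC)c(OC)c1)[C@H]2C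
F5 | step 3 | [3-bromo-4-(bromomethyl)phenoxy]triisopropylsilane | BrCc1ccc(O[Si](C(C)C)(C(C)C)C(C)C)cc1Br
F6 | step 3 | (3-bromo-4-ethylphenoxy)triisopropylsilane | CCc1ccc(O[Si](C(C)C)(C(C)C)C(C)C)cc1Br
F7 | step 3 | [2-ethyl-5-(triisopropylsilyloxy)phenyl]magnesium bromide | CCc1ccc(O[Si](C(C)C)(C(C)C)C(C)C)cc1[Mg]Br
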